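Take one equivalent of partner to the substrate charge as your unit, and count everything as a fraction of that charge.

    substrate + free catalyst → free catalyst + open intermediate (k1 = 37100 M⁻¹ s⁻¹)
    free catalyst + open intermediate ⇌ catalyst intermediate (K2 = 22.8 M⁻¹, k2 = 7970 M⁻¹ s⁻¹)
    partner + catalyst intermediate → free catalyst + product (k3 = 64800 M⁻¹ s⁻¹)
    partner + product ⇌ idle adduct, settled at all times (K4 = 29.6 M⁻¹)
    partner → decomposed reagent (k5 = 0.145 s⁻¹)

the same everywhere: substrate 46 mM; free catalyst 23 µM; time 15 s

| flask | partner |
|---|---|
| ochre | 51.0 mM |
| teal | 100 mM |

- for product the idle adduct is counted in
- run time (ochre): 15 s

- which of these there is most of at the end, counted by the substrate in it, ochre (open intermediate / product / substrate)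
- which of these there is most of at the end, counted by the substrate in it, teal (open intermediate / product / substrate)
- final amount of the leader among these, as a percentage of the substrate charged, in ochre
- final amount of the leader among these, as a percentage of the substrate charged, in teal

Substrate opens with a half-life of 0.81 s by step 1 alone, shorter than the 3.8 s of open intermediate by the forward step 2 alone. So start the reckoning with the whole charge open.

Begin at the end with plenty of partner, where step 3 clears catalyst intermediate at once. Open intermediate then drains with a pseudo-first-order constant of 0.183 s⁻¹. Each unit drained costs one unit of partner, and partner also decays at 0.145 s⁻¹. These two constants are close, so call both k. The sum is then short: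

open fraction = exp(−kt)
partner equivalents = (start − kt) · exp(−kt)

In this sum partner reaches zero at kt = start, so the product fraction is 1 − exp(−start). That gives 67.0 % for ochre and 88.6 % for teal.

You should object that partner is not useful down to zero. Take the other end, with little partner. Catalyst intermediate then also falls back by step 2, and it holds catalyst. The drain carries the factor k3·partner / (k3·partner + k2/K2 + k2·open). With the charge open, a partner level of 11.1 mM brings this factor to half. Join the two ends there. In ochre the partner above that level, per substrate charged, is 0.868; call this the useful equivalents. Teal has 1.93.

product fraction = 1 − exp(−useful equivalents)

This gives 58.0 % for ochre and 85.5 % for teal.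

A second objection is that the constants are not equal: their ratio is 1.26. I accept that error and trust two digits at most. A third is the clock. The drain constant times 15 s is 2.75, more than teal's useful equivalents, but the factor above slows the drain as partner falls. So I commit to product leading in both, with teal's figure as a stopping level that may come late.

The forecast gave product in ochre at 57 % (49 % to 65 %) and product in teal at 79 % (70 % to 87 %), reasoning that “partner runs out first, more severely in ochre”.

The simulation gives product at 57.8 % in ochre and product at 78.6 % in teal. In ochre, step 1 had 71 % of its turnover up to 15 s behind it by 1.50 s, and product stood at 48.3 % by 7.50 s, when partner was down to 8.08 % of its charge. In teal, product went from 59.0 % to 78.6 % between 7.50 s and 15.0 s, below my stopping level, and it stands at 85.9 % after 150 s.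

Now take the neighbour of ochre charged with 31 mM of partner. It has 0.434 useful equivalents against the 0.868 of ochre, so the rule gives 35.2 % product. The flask gives 40.3 %, with 59.7 % left as open intermediate.

The constants are invented, and the outcome is calculated.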